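**Plan**
1. Retrosynthesis: the ArCH2–C(ring) bond is cut first (phenolic Mannich base + cyclic trione). In the dearomatised ring two bonds are then cut: ring C=O carbon to acetyl-bearing carbon, and CH2-bearing carbon to the enol carbon beside the quaternary centre. This releases a two-carbon malonyl unit (Meldrum's acid) and a triketide enol lactone (a 3,3-disubstituted pyran-2,4-dione).
2. Enabling feature: that ring is a 2-acetylcyclohexane-1,3,5-trione, a tetraketide whose ring atoms alternate carbonyl carbon and nucleophilic carbon, so both cut bonds are Claisen bonds. The quaternary C(Me)(geranyl) blocks aromatisation, and only the diketone CH between the ring and the acetyl group can reach the new acyl carbon through a six-membered ring.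
3. Forward order: acetoacetate chain → quaternary alkylation → C-acetylation → pyran-2,4-dione ring → carbocyclic trione ring (malonyl extension, then Claisen closure, copying polyketide synthase logic). The enol lactone and the Meldrum's acid ring are temporary activating rings, both consumed in the key step.
4. Separately: acylphloroglucinol → propargyl ether → 2H-chromene ring → Mannich base; the halves are joined last through the CH2 bridge.
5. Stereochemistry: the one stereocentre is set by alkylation of a valine-derived chiral enamine (auxiliary control). It is quaternary and non-enolisable, so it is carried unchanged; the E-alkene comes from geranyl bromide.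

Key step: step 5

Assumption: the target and the cyclic trione are drawn in the enol tautomer of the given SMILES; these enol forms equilibrate, and the quaternary carbon alone defines the enantiomer (R in this tautomer).
Assumption: in step 2 the sense of induction depends on the additive; the HMPA variant is written as the one giving the (S)-ester. If the sense proves opposite, the ether-additive variant or the D-valine ester is used and nothing else changes.

**Step 1**
Reactants: 1 tert-butyl 2-methyl-3-oxobutanoate; 2 tert-butyl L-valinate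
Product: 3 tert-butyl (2Z)-3-{[(2S)-1-tert-butoxy-3-methyl-1-oxobutan-2-yl]amino}-2-methylbut-2-enoate
Conditions: BF3·OEt2 (3 mol %), toluene, reflux, Dean–Stark trap
Reagents that add atoms: tert-butyl L-valinate 2, CC(C)[C@H](N)C(=O)OC(C)(C)C
Why: Acid-catalysed condensation of a primary amine with a β-keto ester should give the hydrogen-bonded Z-enamino ester (enamine formation), driven by azeotropic removal of water.

**Step 2**
Reactants: 3; 4 geranyl bromide
Product: 6 tert-butyl (2S,4E)-2-acetyl-2,5,9-trimethyldeca-4,8-dienoate, via alkylated imine 5 (not isolated)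
Conditions: LiN(iPr)2 (1.1 equiv), toluene, −78 °C; HMPA (1.0 equiv); 4 (1.2 equiv), −78 → −45 °C; then 10% aq. citric acid, THF, 23 °C
Reagents that add atoms: geranyl bromide 4, CC(C)=CCC/C(C)=C/CBr; water, O
Why: The lithio-enamine is chelated by the valinate ester carbonyl and should be alkylated at the α-carbon by SN2 attack (asymmetric alkylation of a chiral enamine of an α-alkyl β-keto ester, auxiliary control), setting the quaternary centre as S before mild acid hydrolysis of imine 5 returns the ketone and the auxiliary.

**Step 3**
Reactants: 6; 7 1-acetyl-1H-benzotriazole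
Product: 8 tert-butyl (2S,4E)-2,5,9-trimethyl-2-(3-oxobutanoyl)deca-4,8-dienoate
Conditions: MgBr2·OEt2 (2.5 equiv), iPr2NEt (3.0 equiv), 7 (1.3 equiv), CH2Cl2, 23 °C; 1 M aq. HCl work-up
Reagents that add atoms: 1-acetyl-1H-benzotriazole 7, CC(=O)n1nnc2ccccc21
Why: Magnesium chelation of the β-keto ester allows soft enolisation at the acetyl methyl, the only enolisable position because the α-carbon is quaternary, and the enolate should be C-acylated by the acylbenzotriazole (crossed Claisen condensation) and held as the magnesium diketonate.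

**Step 4**
Reactants: 8
Product: 11 (3S)-3-[(2E)-3,7-dimethylocta-2,6-dien-1-yl]-3,6-dimethyl-2H-pyran-2,4(3H)-dione, via bis-silyl derivative 9 (not isolated), via diketo acid 10 (not isolated)
Conditions: Me3SiOTf (2.5 equiv), 2,6-lutidine (3.5 equiv), CH2Cl2, 0 °C; MeOH (2.2 equiv), 0 °C; N,N'-diisopropylcarbodiimide (1.2 equiv), 0 → 23 °C
Reagents that add atoms: none
Why: Buffered silyl triflate should cleave the tert-butyl ester with loss of isobutene without protonating the trisubstituted alkenes, and the acid freed by methanol is closed at once by the carbodiimide onto the enol oxygen of the 1,3-diketone (six-membered enol lactonisation) before it can decarboxylate.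

**Step 5**
Reactants: 11; 12 Meldrum's acid
Product: 15 (4R)-2-acetyl-4-[(2E)-3,7-dimethylocta-2,6-dien-1-yl]-3,5-dihydroxy-4-methylcyclohexa-2,5-dien-1-one, via acyl Meldrum's acid 13 (not isolated), via acylketene 14 (not isolated)
Conditions: 12 (1.1 equiv), DMAP (0.2 equiv), toluene (0.02 M), 23 → 40 °C; then 90 °C
Reagents that add atoms: Meldrum's acid 12, CC1(C)OC(=O)CC(=O)O1
Why: Proposed new method: DMAP-mediated acyl transfer from the enol-lactone carbonyl of 11 (a vinylogous mixed anhydride, hence an activated acyl donor) to C-5 of Meldrum's acid should make the first C–C bond and free the 1,3-diketone in 13; at 90 °C 13 loses acetone and CO2 by retro-hetero-Diels–Alder fragmentation to α-oxoketene 14, whose sp carbon is attacked by the diketone CH to make the second bond. The closest known reaction types are C-acylation of Meldrum's acid by activated acyl donors followed by acylketene trapping, and the base-mediated Claisen cyclisation of 3,5,7-triketo esters to acylphloroglucinols. No ring closes in the first stage; the carbocycle closes in the second by 6-exo-dig attack of the enol carbon on the ketene carbon, an intramolecular Claisen-type C-acylation. No new stereocentre is formed, and the quaternary carbon of 11 has no bond made or broken and cannot enolise, so its configuration is carried through (the descriptor changes from S to R only because the priorities change). The step needs carbonyl attack on 11 rather than conjugate attack at C-6, and C- rather than O-acylation by the ketene: acyl transfer is the normal course for enol esters under DMAP and leads to the strongly stabilised acyl Meldrum's acid, while any O-acylated enol lactone is itself an acyl donor that DMAP should return to the vinylogous acid 15, the thermodynamic sink. The acetyl methyl cannot compete because it would close an eight-membered ring.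

**Step 6**
Reactants: 16 1-(2,4,6-trihydroxyphenyl)butan-1-one; 17 3-chloro-3-methylbut-1-yne
Product: 18 1-{2,6-dihydroxy-4-[(2-methylbut-3-yn-2-yl)oxy]phenyl}butan-1-one
Conditions: 17 (1.2 equiv), K2CO3 (1.1 equiv), KI (0.2 equiv), CuI (2 mol %), acetone, 56 °C
Reagents that add atoms: 3-chloro-3-methylbut-1-yne 17, CC(C)(Cl)C#C
Why: One equivalent of base should deprotonate the most acidic phenol, the one para to the ketone and not tied up in the hydrogen bond to the carbonyl oxygen, and this phenoxide is etherified by the tertiary propargylic chloride (copper-assisted O-alkylation of a phenol).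

**Step 7**
Reactants: 18
Product: 19 1-(5,7-dihydroxy-2,2-dimethyl-2H-chromen-6-yl)butan-1-one
Conditions: Ph3PAuNTf2 (2 mol %), CH2Cl2, 23 °C
Reagents that add atoms: none
Why: π-Activation of the alkyne by the cationic gold phosphine catalyst and 6-endo-dig attack of an ortho carbon (intramolecular hydroarylation, Friedel–Crafts type) should give the 2H-chromene; the ether C–O bond is never broken, so the pyran oxygen is the one para to the butanoyl group, and the two ortho carbons are equivalent.

**Step 8**
Reactants: 19; 20 N,N-dimethylmethaniminium iodide (Eschenmoser's salt)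
Product: 21 1-{8-[(dimethylamino)methyl]-5,7-dihydroxy-2,2-dimethyl-2H-chromen-6-yl}butan-1-one
Conditions: 20 (1.05 equiv), CH2Cl2, 0 → 23 °C; aq. NaHCO3 work-up
Reagents that add atoms: N,N-dimethylmethaniminium iodide 20, C=[N+](C)C.[I-]
Why: Mannich aminomethylation should occur at C-8, the only unsubstituted carbon of the phloroglucinol-type ring, which is far more nucleophilic than the chromene alkene.

**Step 9**
Reactants: 15; 21
Product: 23 (4R)-2-acetyl-6-[(6-butanoyl-5,7-dihydroxy-2,2-dimethyl-2H-chromen-8-yl)methyl]-4-[(2E)-3,7-dimethylocta-2,6-dien-1-yl]-3,5-dihydroxy-4-methylcyclohexa-2,5-dien-1-one, via ortho-quinone methide 22 (not isolated)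
Conditions: 15 (1.0 equiv), 21 (1.0 equiv), toluene, 80 °C, N2
Reagents that add atoms: none
Why: The vinylogous acid 15 protonates the benzylic amine, loss of dimethylamine gives ortho-quinone methide 22, and the trione enolate adds through its only free ring carbon with rearomatisation (Michael addition; alkylation of a 1,3-dicarbonyl by a phenolic Mannich base); 21 has no free aromatic position, so no homodimer can form, and the quaternary stereocentre is not involved.

**Compound list**
1 | tert-butyl 2-methyl-3-oxobutanoate (racemic) | CC(=O)C(C)C(=O)OC(C)(C)C | starting material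
2 | tert-butyl L-valinate | CC(C)[C@H](N)C(=O)OC(C)(C)C | starting material
3 | tert-butyl (2Z)-3-{[(2S)-1-tert-butoxy-3-methyl-1-oxobutan-2-yl]amino}-2-methylbut-2-enoate | CC(C)[C@H](N/C(C)=C(/C)C(=O)OC(C)(C)C)C(=O)OC(C)(C)C | intermediate
4 | geranyl bromide, (2E)-1-bromo-3,7-dimethylocta-2,6-diene | CC(C)=CCC/C(C)=C/CBr | starting material
5 | tert-butyl (2S,4E)-2-{N-[(2S)-1-tert-butoxy-3-methyl-1-oxobutan-2-yl]ethanimidoyl}-2,5,9-trimethyldeca-4,8-dienoate (alkylated imine) | CC(C)[C@H](N=C(C)[C@](C)(C/C=C(\C)CCC=C(C)C)C(=O)OC(C)(C)C)C(=O)OC(C)(C)C | intermediate (not isolated)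
6 | tert-butyl (2S,4E)-2-acetyl-2,5,9-trimethyldeca-4,8-dienoate | CC(=O)[C@](C)(C/C=C(\C)CCC=C(C)C)C(=O)OC(C)(C)C | intermediate
7 | 1-acetyl-1H-benzotriazole | CC(=O)n1nnc2ccccc21 | starting material
8 | tert-butyl (2S,4E)-2,5,9-trimethyl-2-(3-oxobutanoyl)deca-4,8-dienoate | CC(=O)CC(=O)[C@](C)(C/C=C(\C)CCC=C(C)C)C(=O)OC(C)(C)C | intermediate
9 | trimethylsilyl (2S,4E)-2,5,9-trimethyl-2-[3-(trimethylsilyloxy)but-2-enoyl]deca-4,8-dienoate (bis-silyl derivative) | CC(O[Si](C)(C)C)=CC(=O)[C@](C)(C/C=C(\C)CCC=C(C)C)C(=O)O[Si](C)(C)C | intermediate (not isolated)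
10 | (2S,4E)-2,5,9-trimethyl-2-(3-oxobutanoyl)deca-4,8-dienoic acid (diketo acid) | CC(=O)CC(=O)[C@](C)(C/C=C(\C)CCC=C(C)C)C(=O)O | intermediate (not isolated)
11 | (3S)-3-[(2E)-3,7-dimethylocta-2,6-dien-1-yl]-3,6-dimethyl-2H-pyran-2,4(3H)-dione | CC1=CC(=O)[C@](C)(C/C=C(\C)CCC=C(C)C)C(=O)O1 | intermediate
12 | Meldrum's acid, 2,2-dimethyl-1,3-dioxane-4,6-dione | CC1(C)OC(=O)CC(=O)O1 | starting material
13 | 5-[(2R,4E)-1-hydroxy-2,5,9-trimethyl-2-(3-oxobutanoyl)deca-4,8-dien-1-ylidene]-2,2-dimethyl-1,3-dioxane-4,6-dione (acyl Meldrum's acid, enol form) | CC(=O)CC(=O)[C@](C)(C/C=C(\C)CCC=C(C)C)C(O)=C1C(=O)OC(C)(C)OC1=O | intermediate (not isolated)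
14 | (4S,6E)-4,7,11-trimethyl-4-(3-oxobutanoyl)dodeca-1,6,10-triene-1,3-dione (acylketene) | CC(=O)CC(=O)[C@](C)(C/C=C(\C)CCC=C(C)C)C(=O)C=C=O | intermediate (not isolated)
15 | (4R)-2-acetyl-4-[(2E)-3,7-dimethylocta-2,6-dien-1-yl]-3,5-dihydroxy-4-methylcyclohexa-2,5-dien-1-one | CC(=O)C1=C(O)[C@](C)(C/C=C(\C)CCC=C(C)C)C(O)=CC1=O | intermediate
16 | 1-(2,4,6-trihydroxyphenyl)butan-1-one | CCCC(=O)c1c(O)cc(O)cc1O | starting material
17 | 3-chloro-3-methylbut-1-yne | CC(C)(Cl)C#C | starting material
18 | 1-{2,6-dihydroxy-4-[(2-methylbut-3-yn-2-yl)oxy]phenyl}butan-1-one | CCCC(=O)c1c(O)cc(OC(C)(C)C#C)cc1O | intermediate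
19 | 1-(5,7-dihydroxy-2,2-dimethyl-2H-chromen-6-yl)butan-1-one | CCCC(=O)c1c(O)cc2OC(C)(C)C=Cc2c1O | intermediate
20 | N,N-dimethylmethaniminium iodide (Eschenmoser's salt) | C=[N+](C)C.[I-] | starting material
21 | 1-{8-[(dimethylamino)methyl]-5,7-dihydroxy-2,2-dimethyl-2H-chromen-6-yl}butan-1-one | CCCC(=O)c1c(O)c(CN(C)C)c2OC(C)(C)C=Cc2c1O | intermediate
22 | 6-butanoyl-5-hydroxy-2,2-dimethyl-8-methylidene-2H-chromen-7(8H)-one (ortho-quinone methide) | CCCC(=O)C1=C(O)C2=C(OC(C)(C)C=C2)C(=C)C1=O | intermediate (not isolated)
23 | (4R)-2-acetyl-6-[(6-butanoyl-5,7-dihydroxy-2,2-dimethyl-2H-chromen-8-yl)methyl]-4-[(2E)-3,7-dimethylocta-2,6-dien-1-yl]-3,5-dihydroxy-4-methylcyclohexa-2,5-dien-1-one | CCCC(=O)c1c(O)c2c(c(CC3=C(O)[C@@](C)(C/C=C(\C)CCC=C(C)C)C(O)=C(C(C)=O)C3=O)c1O)OC(C)(C)C=C2 | target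

**Totals**
Total steps: 9. Longest linear sequence: 6 (steps 1, 2, 3, 4, 5, 9); steps 6–8 form the convergent branch.

**Steps most likely to fail**

Step 5 (Proposed new method). Acyl transfer from the hindered lactone carbonyl may be slow compared with conjugate addition at C-6 of 11, and the ketene may be lost to intermolecular reactions before it cyclises. The fallback sets out from 11 and returns at 15 by stepwise anionic Claisen chemistry of known type. The lithium enolate of methyl acetate (methyl acetate, LiN(iPr)2, THF, −78 °C, 3 equiv) should open the enol lactone at the lactone carbonyl in a crossed Claisen condensation. This gives methyl (4S,6E)-4,7,11-trimethyl-3-oxo-4-(3-oxobutanoyl)dodeca-6,10-dienoate F1, which is isolated. NaOMe in MeOH at 23 °C (or 2 M aq. KOH) should then close the ring by Claisen condensation of the diketone carbon onto the methyl ester, the known base-mediated cyclisation of 3,5,7-triketo esters to acylphloroglucinol-type rings, to give 15. The aldol mode cannot aromatise because of the quaternary carbon and should revert.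

Step 2. Facial selectivity in the alkylation of the acyclic lithio-enamine may be poor with the bulky tert-butyl ester, or the hindered imine may hydrolyse incompletely. The fallback sets out from 4 and returns at 8 by catalytic asymmetric phase-transfer alkylation of a mixed malonate. 1-tert-Butyl 3-(2,2-diphenylethyl) 2-methylpropanedioate F2 is made from purchased 3-tert-butoxy-2-methyl-3-oxopropanoic acid and 2,2-diphenylethanol (N,N'-diisopropylcarbodiimide, DMAP). It is alkylated with 4 (50% aq. KOH, toluene, −40 °C, 5 mol % of the antipode of the N-spiro binaphthyl ammonium salt 3,4,5-trifluorophenyl-NAS bromide that delivers the S product) to give 1-tert-butyl 3-(2,2-diphenylethyl) (2S)-2-[(2E)-3,7-dimethylocta-2,6-dien-1-yl]-2-methylpropanedioate F3. 1 M KOH in MeOH should cleave only the diphenylethyl ester to give (2S)-3-tert-butoxy-2-[(2E)-3,7-dimethylocta-2,6-dien-1-yl]-2-methyl-3-oxopropanoic acid F4. 1,1'-Carbonyldiimidazole gives tert-butyl (2S,4E)-2-(1H-imidazole-1-carbonyl)-2,5,9-trimethyldeca-4,8-dienoate F5, and the lithium enolate of acetone (acetone, LiN(SiMe3)2, THF, −78 °C, 3 equiv) converts it into 8.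

Step 6. Site selectivity of the O-alkylation among three phenols may be poor (bis-ethers, ortho ethers, C-alkylation). The fallback sets out from 16 and returns at 19, replacing steps 6 and 7 by one condensation with purchased 3-methylbut-2-enal (CC(C)=CC=O) in pyridine at 110 °C. This is a Knoevenagel-type condensation, dehydration to an ortho-quinone methide and oxa-6π electrocyclisation. 19 is then separated by chromatography from its 8-acyl regioisomer; the fallback makes no compound outside the list (F0).

**Further compounds**
F1 | step 5 | methyl (4S,6E)-4,7,11-trimethyl-3-oxo-4-(3-oxobutanoyl)dodeca-6,10-dienoate | CC(=O)CC(=O)[C@](C)(C/C=C(\C)CCC=C(C)C)C(=O)CC(=O)OC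
F2 | step 2 | 1-tert-butyl 3-(2,2-diphenylethyl) 2-methylpropanedioate | CC(C(=O)OC(C)(C)C)C(=O)OCC(c1ccccc1)c1ccccc1
F3 | step 2 | 1-tert-butyl 3-(2,2-diphenylethyl) (2S)-2-[(2E)-3,7-dimethylocta-2,6-dien-1-yl]-2-methylpropanedioate | O=C(OCC(c1ccccc1)c1ccccc1)[C@](C)(C/C=C(\C)CCC=C(C)C)C(=O)OC(C)(C)C
F4 | step 2 | (2S)-3-tert-butoxy-2-[(2E)-3,7-dimethylocta-2,6-dien-1-yl]-2-methyl-3-oxopropanoic acid | OC(=O)[C@](C)(C/C=C(\C)CCC=C(C)C)C(=O)OC(C)(C)C
F5 | step 2 | tert-butyl (2S,4E)-2-(1H-imidazole-1-carbonyl)-2,5,9-trimethyldeca-4,8-dienoate | O=C(n1ccnc1)[C@](C)(C/C=C(\C)CCC=C(C)C)C(=O)OC(C)(C)C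
F0 | step 6 | none | none
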